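**Plan**

1. Rings are lettered A to F from the 2,4,6-trihydroxyphenyl end to the 3,4,5-trihydroxyphenyl end; C-1 of a ring is the carbon whose ether oxygen points toward ring A. All hydroxyls travel as methyl ethers.
2. Enabling feature: ring E has hydrogen only at C-2 and C-6 and oxygen at C-1, C-3, C-4 and C-5. The O–D ether at C-1 lies para to the crowded O–F ether at C-4 and meta to the C-5 oxygen, which is the pattern a vinylketene–ynol ether benzannulation produces.
3. Retrosynthesis: cleave the fourteen O-methyl bonds; cut ring E at C-5–C-6, C-1–C-2 and C-4–C-5 into the ethynyl ether of an A–B–C–D phenol and a ring F diazoketone; cut the tetramer at its three diaryl ether C–O bonds (D C-1–O, C C-1–O, B C-1–O).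
4. Forward: diazoketone (steps 1–4); chain A→B→C→D by three Ullmann couplings in which the hindered phenol is always the nucleophile, each followed by debenzylation (steps 5–15); ethynyl ether (steps 16–17); ring E, the only ring built, closes last (step 18); demethylation (step 19).
5. Stereochemistry: the target has no stereocentre; the enol ether geometry of the diazoketone is erased on aromatisation.

Key step: step 18

Remark: the enol ether double bond of the ring F building block is drawn Z (aryloxy trans to the carbonyl); an E/Z mixture would serve equally because ring E C-4 loses this information.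

**Ring F diazoketone**

Step 1
Reactants: 1 methyl methoxyacetate; 2 methyl formate
Product: 4 methyl 2-methoxy-3-(tosyloxy)acrylate (E/Z mixture), via sodium enolate 3 (not isolated)
Conditions: NaH, HCO2Me (excess), THF, 0 °C to rt; evaporate; TsCl, THF, 0 °C to rt
Reagents that add atoms: p-toluenesulfonyl chloride, Cc1ccc(cc1)S(Cl)(=O)=O
Why: Crossed Claisen condensation with the non-enolisable formate should give the stable sodium enolate of the formyl ester, and O-sulfonylation of that enolate turns the enol oxygen into a leaving group.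

Step 2
Reactants: 4 methyl 2-methoxy-3-(tosyloxy)acrylate; 5 3,4,5-trimethoxyphenol
Product: 6 methyl (Z)-2-methoxy-3-(3,4,5-trimethoxyphenoxy)acrylate
Conditions: K2CO3, DABCO (cat.), MeCN, 50 °C
Reagents that add atoms: none
Why: Addition–elimination (nucleophilic vinylic substitution) of the phenoxide at the β-carbon of the sulfonyloxy acrylate, with DABCO as nucleophilic catalyst, should give the more stable isomer with the aryloxy group trans to the ester through reversible conjugate addition.

Step 3
Reactants: 6 methyl (Z)-2-methoxy-3-(3,4,5-trimethoxyphenoxy)acrylate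
Product: 7 (Z)-2-methoxy-3-(3,4,5-trimethoxyphenoxy)acrylic acid
Conditions: LiOH, THF/H2O, rt; then 1 M HCl to pH 3, 0 °C
Reagents that add atoms: lithium hydroxide, [Li+].[OH-]
Why: Ester saponification, routine for β-aryloxyacrylates; the push–pull enol ether should tolerate brief contact with cold dilute acid.

Step 4
Reactants: 7 (Z)-2-methoxy-3-(3,4,5-trimethoxyphenoxy)acrylic acid
Product: 9 (Z)-1-diazo-3-methoxy-4-(3,4,5-trimethoxyphenoxy)but-3-en-2-one, via acid chloride 8 (not isolated)
Conditions: (COCl)2, DMF (cat.), CH2Cl2, 0 °C; evaporate; CH2N2, Et3N, Et2O, 0 °C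
Reagents that add atoms: diazomethane, C=[N+]=[N-]
Why: Acylation of diazomethane by the acid chloride (first stage of the Arndt–Eistert sequence, with Et3N as HCl scavenger) should outrun pyrazoline formation because the two donor oxygens make the double bond a poor dipolarophile, and the acid chloride has no α-hydrogen from which a ketene could form.

**A–B–C–D chain**

Step 5
Reactants: 10 2,4,6-trimethoxybenzaldehyde
Product: 12 2,4,6-trimethoxyphenol, via aryl formate 11 (not isolated)
Conditions: 30% H2O2, H2SO4 (cat.), MeOH, rt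
Reagents that add atoms: hydrogen peroxide, OO
Why: Acid-catalysed Dakin oxidation, in which the electron-rich aryl group migrates to oxygen and the formate is methanolysed in the same pot.

Step 6
Reactants: 13 4-bromo-2,6-dimethoxyphenol
Product: 14 2-(benzyloxy)-5-bromo-1,3-dimethoxybenzene
Conditions: BnBr, K2CO3, DMF, 50 °C
Reagents that add atoms: benzyl bromide, BrCc1ccccc1
Why: Williamson ether synthesis masks the flanked phenol as a benzyl ether that can later be removed beside methyl ethers.

Step 7
Reactants: 12 2,4,6-trimethoxyphenol; 14 2-(benzyloxy)-5-bromo-1,3-dimethoxybenzene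
Product: 15 2-(benzyloxy)-1,3-dimethoxy-5-(2,4,6-trimethoxyphenoxy)benzene (A–B benzyl ether)
Conditions: CuI (10 mol %), picolinic acid (20 mol %), K3PO4, DMSO, 90 °C, under argon
Reagents that add atoms: none
Why: Ligand-accelerated Ullmann diaryl ether synthesis, in which the di-ortho-methoxy phenoxide is the nucleophile and the bromide has both ortho positions free, the pairing this catalyst system handles.

Step 8
Reactants: 15 A–B benzyl ether
Product: 16 2,6-dimethoxy-4-(2,4,6-trimethoxyphenoxy)phenol (A–B phenol)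
Conditions: H2 (1 atm), 10% Pd/C, EtOAc/MeOH, rt
Reagents that add atoms: none
Why: Catalytic hydrogenolysis of the benzyl aryl ether, which leaves methyl and diaryl ethers untouched.

Step 9
Reactants: 17 2,3,4-trimethoxybenzaldehyde
Product: 19 2,3,4-trimethoxyphenol, via aryl formate 18 (not isolated)
Conditions: 30% H2O2, H2SO4 (cat.), MeOH, rt
Reagents that add atoms: hydrogen peroxide, OO
Why: Dakin oxidation as in step 5, favoured by the ortho- and para-methoxy groups on the migrating ring.

Step 10
Reactants: 19 2,3,4-trimethoxyphenol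
Product: 20 6-bromo-2,3,4-trimethoxyphenol
Conditions: NBS, iPr2NH (cat.), CH2Cl2, 0 °C
Reagents that add atoms: N-bromosuccinimide, O=C1CCC(=O)N1Br
Why: Amine-mediated electrophilic ortho-bromination of a phenol; the para position is blocked by a methoxy group, so bromine should enter C-6, ortho to the hydroxyl, in preference to C-5.

Step 11
Reactants: 20 6-bromo-2,3,4-trimethoxyphenol
Product: 21 2-(benzyloxy)-1-bromo-3,4,5-trimethoxybenzene
Conditions: BnBr, K2CO3, DMF, 50 °C
Reagents that add atoms: benzyl bromide, BrCc1ccccc1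
Why: Williamson ether synthesis removes the free phenol so the bromide cannot couple with itself in the next step.

Step 12
Reactants: 16 A–B phenol; 21 2-(benzyloxy)-1-bromo-3,4,5-trimethoxybenzene
Product: 22 2-(benzyloxy)-1-[2,6-dimethoxy-4-(2,4,6-trimethoxyphenoxy)phenoxy]-3,4,5-trimethoxybenzene (A–B–C benzyl ether)
Conditions: CuI (20 mol %), picolinic acid (40 mol %), K3PO4, DMSO, 100 °C, under argon
Reagents that add atoms: none
Why: Ullmann diaryl ether synthesis forming the B C-4–O–C C-1 bond; the catalyst system is established for di-ortho-substituted phenoxides with ortho-substituted aryl halides, and the bromide keeps one ortho position (ring C C-6) free.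

Step 13
Reactants: 22 A–B–C benzyl ether
Product: 23 6-[2,6-dimethoxy-4-(2,4,6-trimethoxyphenoxy)phenoxy]-2,3,4-trimethoxyphenol (A–B–C phenol)
Conditions: H2 (1 atm), 10% Pd/C, EtOAc/MeOH, rt
Reagents that add atoms: none
Why: Hydrogenolysis of the benzyl ether frees the ring C C-2 hydroxyl as the nucleophile for the next coupling.

Step 14
Reactants: 23 A–B–C phenol; 14 2-(benzyloxy)-5-bromo-1,3-dimethoxybenzene
Product: 24 2-(benzyloxy)-5-{6-[2,6-dimethoxy-4-(2,4,6-trimethoxyphenoxy)phenoxy]-2,3,4-trimethoxyphenoxy}-1,3-dimethoxybenzene (A–B–C–D benzyl ether)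
Conditions: CuI (20 mol %), picolinic acid (40 mol %), K3PO4, DMSO, 100 °C, under argon
Reagents that add atoms: none
Why: Ullmann diaryl ether synthesis in which the doubly flanked ring C C-2 oxygen is the nucleophile and the unhindered bromide supplies ring D, so no substitution at a flanked carbon is required.

Step 15
Reactants: 24 A–B–C–D benzyl ether
Product: 25 4-{6-[2,6-dimethoxy-4-(2,4,6-trimethoxyphenoxy)phenoxy]-2,3,4-trimethoxyphenoxy}-2,6-dimethoxyphenol (A–B–C–D phenol)
Conditions: H2 (1 atm), 10% Pd/C, EtOAc/MeOH, rt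
Reagents that add atoms: none
Why: Hydrogenolysis of the benzyl ether frees the ring D C-4 hydroxyl that will become the ynol ether oxygen.

**Ynol ether, ring E and deprotection**

Step 16
Reactants: 25 A–B–C–D phenol; 26 trichloroethylene
Product: 28 (E)-1,2-dichlorovinyl ether of 25, via dichloroacetylene 27 (not isolated)
Conditions: K2CO3, DMF, 70 °C
Reagents that add atoms: none
Why: Base-induced loss of HCl from trichloroethylene gives dichloroacetylene, to which the phenoxide adds anti (first stage of the dichlorovinyl ether route to ynol ethers); the small linear electrophile should be insensitive to the two ortho-methoxy groups.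

Step 17
Reactants: 28 (E)-1,2-dichlorovinyl ether of 25
Product: 31 ethynyl ether of 25 (A–B–C–D ynol ether), via chloroethynyl ether 29 (not isolated), via lithium acetylide 30 (not isolated)
Conditions: n-BuLi (2.3 equiv), THF, −78 to −40 °C; MeOH, −78 °C; used at once
Reagents that add atoms: none
Why: Vinyl deprotonation with β-elimination of LiCl, then chlorine–lithium exchange and cold protonation (second stage of the dichlorovinyl ether route), should be faster at −78 °C than ortho-lithiation of the methoxyarenes.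

Step 18
Reactants: 31 A–B–C–D ynol ether; 9 (Z)-1-diazo-3-methoxy-4-(3,4,5-trimethoxyphenoxy)but-3-en-2-one
Product: 36 A–F hexamer monophenol (free OH at ring E C-5; fourteen OMe), via vinylketene 32 (not isolated), via vinylcyclobutenone 33 (not isolated), via dienylketene 34 (not isolated), via cyclohexadienone 35 (not isolated)
Conditions: hν (365 nm), CH2Cl2, rt, 9 added slowly (1.3 equiv); then PhMe, 80 °C; then K2CO3, MeOH, rt
Reagents that add atoms: none
Why: Irradiation of 9 expels N2 and the alkenyl group migrates (photochemical Wolff rearrangement) to give vinylketene 32, whose carbonyl carbon is attacked by the nucleophilic terminal carbon of ynol ether 31 in a [2+2] cycloaddition that forms E C-5–C-6 and E C-1–C-2 in vinylcyclobutenone 33. Reversible 4π electrocyclic opening of 33 gives dienylketene 34, and ring E is closed by a thermal 6π disrotatory electrocyclisation (E C-4–C-5) to cyclohexadienone 35, which tautomerises to the phenol. This is the Danheiser benzannulation in its diazoketone form, known for alkoxy- and siloxyalkynes. No stereocentre survives: the sp3 centres of 33 and 35 are racemic and are erased by ring opening and aromatisation, and the Z enol ether only places the ring F aryloxy group outward in the 6π transition state. The required regiochemistry (O–D meta to the new hydroxyl and para to O–F) follows from the polarity of the ynol ether. Cross-cycloaddition over ketene dimerisation is favoured by slow addition of 9 at a wavelength only the diazoketone absorbs, and any product O-acylated by excess ketene is returned by the K2CO3/MeOH treatment.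

Step 19
Reactants: 36 A–F hexamer monophenol
Product: 37 CNP0270681.0 (target; all fifteen hydroxyls free)
Conditions: BBr3 (excess), CH2Cl2, −78 °C to rt; MeOH then H2O; under argon
Reagents that add atoms: none
Why: Lewis-acid-mediated cleavage of aryl methyl ethers (bromide attacks the O-methyl carbon of the borane adduct in an SN2 step) should spare the diaryl ethers, which have no sp3 carbon on oxygen; the polyphenol is handled under argon.

**Compound list**

1 | methyl methoxyacetate | COCC(=O)OC | starting material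
2 | methyl formate | COC=O | starting material
3 | sodium enolate of methyl 2-methoxy-3-oxopropanoate (geometry not fixed) | [Na+].[O-]C=C(OC)C(=O)OC | intermediate
4 | methyl 2-methoxy-3-(tosyloxy)acrylate (E/Z mixture) | COC(=O)C(OC)=COS(=O)(=O)c1ccc(C)cc1 | intermediate
5 | 3,4,5-trimethoxyphenol | COc1cc(O)cc(OC)c1OC | starting material
6 | methyl (Z)-2-methoxy-3-(3,4,5-trimethoxyphenoxy)acrylate | COC(=O)/C(OC)=C/Oc1cc(OC)c(OC)c(OC)c1 | intermediate
7 | (Z)-2-methoxy-3-(3,4,5-trimethoxyphenoxy)acrylic acid | OC(=O)/C(OC)=C/Oc1cc(OC)c(OC)c(OC)c1 | intermediate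
8 | (Z)-2-methoxy-3-(3,4,5-trimethoxyphenoxy)acryloyl chloride | ClC(=O)/C(OC)=C/Oc1cc(OC)c(OC)c(OC)c1 | intermediate
9 | (Z)-1-diazo-3-methoxy-4-(3,4,5-trimethoxyphenoxy)but-3-en-2-one | [N-]=[N+]=CC(=O)/C(OC)=C/Oc1cc(OC)c(OC)c(OC)c1 | intermediate
10 | 2,4,6-trimethoxybenzaldehyde | COc1cc(OC)c(C=O)c(OC)c1 | starting material
11 | 2,4,6-trimethoxyphenyl formate | COc1cc(OC)c(OC=O)c(OC)c1 | intermediate
12 | 2,4,6-trimethoxyphenol | COc1cc(OC)c(O)c(OC)c1 | intermediate
13 | 4-bromo-2,6-dimethoxyphenol | COc1cc(Br)cc(OC)c1O | starting material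
14 | 2-(benzyloxy)-5-bromo-1,3-dimethoxybenzene | COc1cc(Br)cc(OC)c1OCc1ccccc1 | intermediate
15 | 2-(benzyloxy)-1,3-dimethoxy-5-(2,4,6-trimethoxyphenoxy)benzene (A–B benzyl ether) | COc1cc(OC)c(Oc2cc(OC)c(OCc3ccccc3)c(OC)c2)c(OC)c1 | intermediate
16 | 2,6-dimethoxy-4-(2,4,6-trimethoxyphenoxy)phenol (A–B phenol) | COc1cc(OC)c(Oc2cc(OC)c(O)c(OC)c2)c(OC)c1 | intermediate
17 | 2,3,4-trimethoxybenzaldehyde | COc1ccc(C=O)c(OC)c1OC | starting material
18 | 2,3,4-trimethoxyphenyl formate | COc1ccc(OC=O)c(OC)c1OC | intermediate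
19 | 2,3,4-trimethoxyphenol | COc1ccc(O)c(OC)c1OC | intermediate
20 | 6-bromo-2,3,4-trimethoxyphenol | COc1cc(Br)c(O)c(OC)c1OC | intermediate
21 | 2-(benzyloxy)-1-bromo-3,4,5-trimethoxybenzene | COc1cc(Br)c(OCc2ccccc2)c(OC)c1OC | intermediate
22 | 2-(benzyloxy)-1-[2,6-dimethoxy-4-(2,4,6-trimethoxyphenoxy)phenoxy]-3,4,5-trimethoxybenzene (A–B–C benzyl ether) | COc1cc(Oc2c(OC)cc(Oc3c(OC)cc(OC)cc3OC)cc2OC)c(OCc2ccccc2)c(OC)c1OC | intermediate
23 | 6-[2,6-dimethoxy-4-(2,4,6-trimethoxyphenoxy)phenoxy]-2,3,4-trimethoxyphenol (A–B–C phenol) | COc1cc(Oc2c(OC)cc(Oc3c(OC)cc(OC)cc3OC)cc2OC)c(O)c(OC)c1OC | intermediate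
24 | 2-(benzyloxy)-5-{6-[2,6-dimethoxy-4-(2,4,6-trimethoxyphenoxy)phenoxy]-2,3,4-trimethoxyphenoxy}-1,3-dimethoxybenzene (A–B–C–D benzyl ether) | COc1cc(Oc2c(OC)cc(Oc3c(OC)cc(OC)cc3OC)cc2OC)c(Oc2cc(OC)c(OCc3ccccc3)c(OC)c2)c(OC)c1OC | intermediate
25 | 4-{6-[2,6-dimethoxy-4-(2,4,6-trimethoxyphenoxy)phenoxy]-2,3,4-trimethoxyphenoxy}-2,6-dimethoxyphenol (A–B–C–D phenol) | COc1cc(Oc2c(OC)cc(Oc3c(OC)cc(OC)cc3OC)cc2OC)c(Oc2cc(OC)c(O)c(OC)c2)c(OC)c1OC | intermediate
26 | trichloroethylene | ClC=C(Cl)Cl | starting material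
27 | dichloroacetylene | ClC#CCl | intermediate
28 | (E)-1,2-dichlorovinyl ether of 25 (ring D C-4 O–C(Cl)=CHCl) | COc1cc(Oc2c(OC)cc(Oc3c(OC)cc(OC)cc3OC)cc2OC)c(Oc2cc(OC)c(O/C(Cl)=C\Cl)c(OC)c2)c(OC)c1OC | intermediate
29 | chloroethynyl ether of 25 (ring D C-4 O–C≡C–Cl) | COc1cc(Oc2c(OC)cc(Oc3c(OC)cc(OC)cc3OC)cc2OC)c(Oc2cc(OC)c(OC#CCl)c(OC)c2)c(OC)c1OC | intermediate
30 | lithium acetylide of 31 (ring D C-4 O–C≡C–Li) | COc1cc(Oc2c(OC)cc(Oc3c(OC)cc(OC)cc3OC)cc2OC)c(Oc2cc(OC)c(OC#C[Li])c(OC)c2)c(OC)c1OC | intermediate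
31 | ethynyl ether of 25 (ring D C-4 O–C≡CH; A–B–C–D ynol ether) | COc1cc(Oc2c(OC)cc(Oc3c(OC)cc(OC)cc3OC)cc2OC)c(Oc2cc(OC)c(OC#C)c(OC)c2)c(OC)c1OC | intermediate
32 | (Z)-3-methoxy-4-(3,4,5-trimethoxyphenoxy)buta-1,3-dien-1-one (vinylketene) | O=C=C/C(OC)=C/Oc1cc(OC)c(OC)c(OC)c1 | intermediate
33 | 3-(A–B–C–D aryloxy)-4-[(Z)-1-methoxy-2-(3,4,5-trimethoxyphenoxy)vinyl]cyclobut-2-en-1-one (racemic vinylcyclobutenone) | COc1cc(Oc2c(OC)cc(Oc3c(OC)cc(OC)cc3OC)cc2OC)c(Oc2cc(OC)c(OC3=CC(=O)C3/C(OC)=C/Oc3cc(OC)c(OC)c(OC)c3)c(OC)c2)c(OC)c1OC | intermediate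
34 | (3E,5Z)-3-(A–B–C–D aryloxy)-5-methoxy-6-(3,4,5-trimethoxyphenoxy)hexa-1,3,5-trien-1-one (dienylketene) | COc1cc(Oc2c(OC)cc(Oc3c(OC)cc(OC)cc3OC)cc2OC)c(Oc2cc(OC)c(O/C(=C/C(OC)=C/Oc3cc(OC)c(OC)c(OC)c3)C=C=O)c(OC)c2)c(OC)c1OC | intermediate
35 | 3-(A–B–C–D aryloxy)-5-methoxy-6-(3,4,5-trimethoxyphenoxy)cyclohexa-2,4-dien-1-one (racemic cyclohexadienone) | COc1cc(Oc2c(OC)cc(Oc3c(OC)cc(OC)cc3OC)cc2OC)c(Oc2cc(OC)c(OC3=CC(=O)C(Oc4cc(OC)c(OC)c(OC)c4)C(OC)=C3)c(OC)c2)c(OC)c1OC | intermediate
36 | A–F hexamer monophenol: ring E carries O–D at C-1, OMe at C-3, 3,4,5-trimethoxyphenoxy at C-4 and free OH at C-5; fourteen OMe in all | COc1cc(Oc2c(OC)cc(Oc3c(OC)cc(OC)cc3OC)cc2OC)c(Oc2cc(OC)c(Oc3cc(O)c(Oc4cc(OC)c(OC)c(OC)c4)c(OC)c3)c(OC)c2)c(OC)c1OC | intermediate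
37 | CNP0270681.0 | Oc1cc(O)c(Oc2cc(O)c(Oc3cc(O)c(O)c(O)c3Oc3cc(O)c(Oc4cc(O)c(Oc5cc(O)c(O)c(O)c5)c(O)c4)c(O)c3)c(O)c2)c(O)c1 | target

**Totals**

Total steps: 19. Longest linear sequence: 11 steps (10 → 12 → 15 → 16 → 22 → 23 → 24 → 25 → 28 → 31 → 36 → 37; the branch from 17 is equally long).

**Steps most likely to fail**

1. Step 18. The vinylketene may be consumed by dimerisation or by acylating the phenolic product faster than the bulky aryl ynol ether captures it, and the ynol ether may hydrate or oligomerise during irradiation and heating. Fallback, setting out from 25 and rejoining at 37: ring E would be brought in as a pre-formed arene. Phenol 13 and commercial 3,4,5-trimethoxyphenylboronic acid would be joined by Chan–Lam coupling (Cu(OAc)2, pyridine, 4 Å molecular sieves, air, CH2Cl2, rt), which leaves the aryl bromide untouched, to give 5-bromo-1,3-dimethoxy-2-(3,4,5-trimethoxyphenoxy)benzene F1. Ullmann coupling of the hindered phenol 25 with the unhindered bromide F1 (CuI, picolinic acid, K3PO4, DMSO, 100 °C) would give the pentadeca-O-methyl ether of the target F2, and BBr3 as in step 19 would lead to 37.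

2. Step 17. n-BuLi may metalate the polymethoxyarene rings in competition with vinyl deprotonation and chlorine–lithium exchange, and the terminal aryl ethynyl ether may oligomerise or hydrate during quench and concentration. Fallback, setting out from 28 and rejoining at 36: the lithium acetylide 30 would be quenched with Me3SiCl instead of methanol to give the storable (trimethylsilyl)ethynyl ether of 25 F3, which can be purified from metalation by-products. Benzannulation of F3 with 9 under the conditions of step 18 would give the hexamer phenol carrying SiMe3 at ring E C-6 F4, and protodesilylation of the electron-rich ring (TFA, CH2Cl2, 0 °C) would return 36.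

3. Step 12. Copper insertion into the electron-rich, ortho-substituted bromide, paired with a di-ortho-substituted phenoxide, may be too slow, so that hydrodebromination and oxidative degradation of the phenol take over. Fallback, setting out from 21 and 16 and rejoining at 22: bromine–lithium exchange on 21 (n-BuLi, THF, −78 °C) would give [2-(benzyloxy)-3,4,5-trimethoxyphenyl]lithium F5, and B(OiPr)3 followed by dilute HCl would give [2-(benzyloxy)-3,4,5-trimethoxyphenyl]boronic acid F6. Chan–Lam coupling of F6 with phenol 16 (Cu(OAc)2, pyridine, 4 Å molecular sieves, air, CH2Cl2, rt) would give 22 by transmetalation instead of oxidative addition.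

**Further compounds**

F1 | step 18 | 5-bromo-1,3-dimethoxy-2-(3,4,5-trimethoxyphenoxy)benzene | COc1cc(Br)cc(OC)c1Oc1cc(OC)c(OC)c(OC)c1
F2 | step 18 | pentadeca-O-methyl ether of 37 (36 with OMe at ring E C-5) | COc1cc(Oc2c(OC)cc(Oc3c(OC)cc(OC)cc3OC)cc2OC)c(Oc2cc(OC)c(Oc3cc(OC)c(Oc4cc(OC)c(OC)c(OC)c4)c(OC)c3)c(OC)c2)c(OC)c1OC
F3 | step 17 | (trimethylsilyl)ethynyl ether of 25 (ring D C-4 O–C≡C–SiMe3) | COc1cc(Oc2c(OC)cc(Oc3c(OC)cc(OC)cc3OC)cc2OC)c(Oc2cc(OC)c(OC#C[Si](C)(C)C)c(OC)c2)c(OC)c1OC
F4 | step 17 | 36 carrying SiMe3 at ring E C-6 | COc1cc(Oc2c(OC)cc(Oc3c(OC)cc(OC)cc3OC)cc2OC)c(Oc2cc(OC)c(Oc3c([Si](C)(C)C)c(O)c(Oc4cc(OC)c(OC)c(OC)c4)c(OC)c3)c(OC)c2)c(OC)c1OC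
F5 | step 12 | [2-(benzyloxy)-3,4,5-trimethoxyphenyl]lithium | COc1cc([Li])c(OCc2ccccc2)c(OC)c1OC
F6 | step 12 | [2-(benzyloxy)-3,4,5-trimethoxyphenyl]boronic acid | COc1cc(B(O)O)c(OCc2ccccc2)c(OC)c1OC
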